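## The problem

The target (32) is an ent-labdane. Ring A of its trans-fused decalin carries the C3 carbinol, the C4 gem-dimethyl group and the angular C20 methyl on the quaternary C10. Ring B carries the C7=C8 alkene with the C17 hydroxymethyl group and, at C9, a five-carbon chain that ends in a methyl ester and has a methyl-bearing stereocentre at C13. Four of the five stereocentres (C3, C5, C9, C10) lie in the bicycle and can be made to depend on one another. An equatorial C3 oxygen on a forming ring A chair can fix C5 and C10, and the axial C20 methyl then shields one face of C9. C13 is too far from the ring to be controlled by it and must arrive in a building block of known configuration. The hard point is C10: it is quaternary and 1,3 to the axial C4 methyl, so any bond made to it is made against a syn-axial methyl group. The methyl ester rules out organolithium, hydride and hydroxide reagents once the chain is attached. The allylic alcohol and the trisubstituted alkene (which acid can shift to C8=C9) should appear last, and C9 is epimerisable whenever C8 is a ketone. The feature that opens the structure is that C5 and C10 are neighbours in ring A, with C10 two carbons from C8 and C5 one carbon from C6. C10 can therefore be the β-carbon of a C8 enone and C5 the γ-carbon of an allylsilane. Joining them closes ring A and leaves C6 and C8 in the 1,5-relationship that ring B needs.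

## Retrosynthesis

**C3–O and C8–C17.** The free C3 hydroxyl of 32 is unmasked last from silyl ether 31. The C8–C17 bond of 31 is cut to enol triflate 30 and a hydroxymethyl tin reagent. This brings C17 in at the alcohol oxidation level. A carbonylation–reduction sequence would instead have to tell a new ester from the side-chain ester. Triflate 30 comes from ketone 28 by kinetic enolisation towards C7, which is asked to place the alkene at C7=C8 and not at C8=C9.

**C9–C11.** The chain is detached from ketone 28 as an aldol condensation: dienone 27, from aldol adduct 25, from bicyclic enone 20 and aldehyde ester 23. Direct alkylation of the C9 enolate with an alkyl iodide would put the chain anti to C20, the wrong epimer, and would rely on an equilibration whose outcome at this position is not clear-cut. In the aldol route C9 is trigonal in 27, and hydrogenation delivers H9 anti to C20, so the chain ends up equatorial under kinetic control. Enone 20 can only be deprotonated at C9, so the regiochemistry of chain attachment is built in. Aldehyde 23 comes in two steps from half-ester 21 through hydroxy ester 22 and carries C13.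

**C6=C7 (ring B).** Enone 20 is opened by a retro-aldol condensation to keto aldehyde 18. Only the methyl carbon C7 can reach the C6 aldehyde through a six-membered ring. The aldehyde is written back to the vinyl group of 16, a spectator that survives Lewis acid and is unveiled by ozonolysis.

**C5–C10 (ring A, key step).** Cyclohexane 16 is cut between its two adjacent ring stereocentres to the acyclic (E)-enone (E)-allylsilane 14. This removes the ring, the quaternary centre and two stereocentres at once. The precursor keeps a single stereocentre, C3, which any other ring A closure would also need. The forward reaction must form a bond between two congested carbons and place C20 rather than the enone arm in the axial site.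

**C8–C9, C6=C7′, C3–C4.** The enone of 14 is made last from (E)-alkenyl iodide 11 by iodine–lithium exchange and acylation, so its geometry is inherited and not created. A Horner–Wadsworth–Emmons reaction on a methyl ketone would give E/Z mixtures. The allylsilane of 11 comes from terminal alkene 9 and allyltrimethylsilane 10 by cross-metathesis. This is done before the enone exists so that no second reactive alkene is present. Silyl ether 9 comes from alcohol 8. The C3–C4 bond of 8 is cut to aldehyde 4 and allene 5 (reverse prenylation), which supplies C3, the gem-dimethyl carbon and the C5=C6 vinyl group in one asymmetric step. An isobutyrate aldol would need three further steps to turn its ester into that vinyl group. Aldehyde 4 comes from alcohol 3, the carboalumination–iodination product of pent-4-yn-1-ol 1.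

## Roads not taken

**Alternative 1:** The C10–C20 and C9–C20 bonds are made on a ring B derived from an aromatic precursor. Allylic alcohol A1 (C8 carbinol, C9=C10 alkene) is treated with Et2Zn and CH2I2, and the zinc carbenoid, held by the C8 oxygen, closes the cyclopropane to give A2. Oxidation to the cyclopropyl ketone and reductive opening of the C9–C20 bond (Li in NH3) would then reveal the angular methyl and a regiodefined C9 enolate.
- Merits: hydroxyl-directed cyclopropanation is one of the most dependable ways to choose the face of a ring-fusion alkene, and the enolate appears exactly where the chain must go. On the security of C10 this road is better than the chosen one.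
- Weak points: the face is chosen relative to the C8 carbinol, which must first be set relative to C5 and C3. C3, C4 and C5 have to be built on a reduced aromatic ring with several redox steps. Trapping the C9 enolate with the chain electrophile gives the chain anti to C20, the wrong epimer.
- Comparison: the chosen plan draws three ring stereocentres from one acyclic carbinol in fewer steps and sets C9 by hydrogen delivery rather than alkylation.

**Alternative 2:** Ring B comes from (S)-carvone, and the C3–C4 bond is made last in ring A. In keto aldehyde A3, Fe(acac)3 and PhSiH3 transfer a hydrogen atom to the isopropenyl CH2, and the tertiary C4 radical adds to the tethered C3 aldehyde to give bicyclic enone A4.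
- Merits: C5 comes from the chiral pool, C10 is set by alkylation trans to the isopropenyl group (more reliable than the facial choice in the chosen key step), a radical forms the hindered C3–C4 bond easily, and the C7=C8 alkene with its C17 carbon is present from the start. It reaches a bicyclic core in fewer steps.
- Weak points: in A4 C9 is a ketone flanked by the quaternary C10. The chain would have to be added to that carbonyl and the oxygen then removed with control of C9. C17 is a methyl group that needs a late, regioselective allylic oxidation, and the C3 configuration rests on an untested radical addition to an aldehyde.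
- Comparison: the chosen plan has C8 as the carbonyl, so C9 is functionalised as an enolate carbon and C17 enters already oxidised.

**Alternative 3:** The C9–C10 and C7–C8 bonds are cut together. Ring A diene A5 (C10=C5–C6=C7) and side-chain ynone A6 (C8≡C9) combine in a Diels–Alder reaction, thermally or with EtAlCl2, to give cyclohexa-1,4-diene A7.
- Merits: it is the most convergent plan. Every carbon of the target, including C17 and the C13 centre, is in place after one step.
- Weak points: the diene terminus C10 is fully substituted, so the cycloaddition is slow and needs forcing. Its facial selectivity at C10 is governed only by the remote C3 substituent. A7 then requires reduction of C5=C6 to the trans fusion, migration of C8=C9 to C7=C8, removal of the C11 oxygen and control of C9, each a selectivity problem.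
- Comparison: the chosen plan is linear and longer to assemble, but it fixes C5 and C10 in one event on a chair organised by C3 and needs no deoxygenation.

Key step: step 7

Remark: positions are numbered as in labdane (C1–C20) throughout, and (−)-Ipc2BH, made from (+)-α-pinene and BH3·SMe2, is taken as a stock reagent.

## Route

Step 1
Reactants: 1 pent-4-yn-1-ol
Product: 3 (4E)-5-iodo-4-methylpent-4-en-1-ol, via alkenylalane 2 (not isolated)
Conditions: AlMe3 (3 equiv), Cp2ZrCl2 (0.25 equiv), CH2Cl2, 0 °C to rt; then I2, THF, −30 to 0 °C; aq. K2CO3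
Reagents that add atoms: trimethylaluminium, C[Al](C)C; iodine, II
Why: Negishi zirconium-catalysed carboalumination adds methyl and aluminium syn across the alkyne with the metal at the terminus, and iodinolysis retains the geometry, so the chain ends up trans to iodine (E). The hydroxyl is carried as its aluminium alkoxide.

Step 2
Reactants: 3 (4E)-5-iodo-4-methylpent-4-en-1-ol
Product: 4 (4E)-5-iodo-4-methylpent-4-enal
Conditions: Dess–Martin periodinane, NaHCO3, CH2Cl2, 0 °C to rt
Reagents that add atoms: none
Why: Dess–Martin oxidation of a primary alcohol stops at the aldehyde under buffered conditions that leave the alkenyl iodide and its geometry untouched.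

Step 3
Reactants: 4 (4E)-5-iodo-4-methylpent-4-enal; 5 3-methylbuta-1,2-diene
Product: 8 (4R,7E)-8-iodo-3,3,7-trimethylocta-1,7-dien-4-ol, via prenylborane 6 (not isolated), via borinate 7 (not isolated)
Conditions: (−)-Ipc2BH, 5, THF, −25 °C; then 4, −78 °C; NaOH, H2O2, 0 °C to rt
Reagents that add atoms: none
Why: Brown reverse prenylation: hydroboration of the allene gives the prenylborane, which adds to the aldehyde through its γ-carbon in a chair transition state and forms C3–C4 together with the gem-dimethyl carbon and the C5=C6 vinyl group. The isopinocampheyl groups from (+)-α-pinene direct attack to the Si face of the aldehyde, which here corresponds to the (R) carbinol at C3.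

Step 4
Reactants: 8 (4R,7E)-8-iodo-3,3,7-trimethylocta-1,7-dien-4-ol
Product: 9 tert-butyl{[(4R,7E)-8-iodo-3,3,7-trimethylocta-1,7-dien-4-yl]oxy}dimethylsilane
Conditions: TBSOTf, 2,6-lutidine, CH2Cl2, −78 to 0 °C
Reagents that add atoms: tert-butyldimethylsilyl trifluoromethanesulfonate, CC(C)(C)[Si](C)(C)OS(=O)(=O)C(F)(F)F
Why: Silylation with the silyl triflate is used because the carbinol is next to a quaternary carbon. The bulky ether later occupies the equatorial site of the ring A chair and withstands the Lewis acid, base and hydrogenation steps.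

Step 5
Reactants: 9 tert-butyl{[(4R,7E)-8-iodo-3,3,7-trimethylocta-1,7-dien-4-yl]oxy}dimethylsilane; 10 allyltrimethylsilane
Product: 11 tert-butyl{[(1E,5R,7E)-1-iodo-2,6,6-trimethyl-9-(trimethylsilyl)nona-1,7-dien-5-yl]oxy}dimethylsilane
Conditions: 10 (4 equiv), second-generation Hoveyda–Grubbs catalyst (5 mol %), CH2Cl2, 40 °C
Reagents that add atoms: none
Why: Olefin cross-metathesis between a terminal alkene on a quaternary carbon, which cannot homodimerise, and an excess of a reactive allylsilane; the tert-alkyl substituent permits only the (E) alkene. The trisubstituted iodoalkene does not engage the ruthenium carbene.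

Step 6
Reactants: 11 tert-butyl{[(1E,5R,7E)-1-iodo-2,6,6-trimethyl-9-(trimethylsilyl)nona-1,7-dien-5-yl]oxy}dimethylsilane
Product: 14 (3E,7R,9E)-7-[(tert-butyldimethylsilyl)oxy]-4,8,8-trimethyl-11-(trimethylsilyl)undeca-3,9-dien-2-one, via alkenyllithium 12 (not isolated), via lithium hemiaminal 13 (not isolated)
Conditions: t-BuLi (2.1 equiv), Et2O, −78 °C; then N-methoxy-N-methylacetamide, −78 to 0 °C; aq. NH4Cl
Reagents that add atoms: N-methoxy-N-methylacetamide, CC(=O)N(C)OC
Why: Iodine–lithium exchange occurs with retention at the alkene, and the alkenyllithium acylates the Weinreb amide once because the chelated adduct releases the ketone only on work-up. C8 is therefore cis to C20, the (E)-enone.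

Step 7
Reactants: 14 (3E,7R,9E)-7-[(tert-butyldimethylsilyl)oxy]-4,8,8-trimethyl-11-(trimethylsilyl)undeca-3,9-dien-2-one
Product: 16 1-[(1S,2S,4R)-4-[(tert-butyldimethylsilyl)oxy]-2-ethenyl-1,3,3-trimethylcyclohexyl]propan-2-one, via trichlorotitanium enolate 15 (not isolated)
Conditions: TiCl4 (1.1 equiv), CH2Cl2, −78 °C; aq. NaHCO3
Reagents that add atoms: none
Why: TiCl4 binds the ketone oxygen and makes C10 electrophilic; the allylsilane attacks through its γ-carbon C5, the β-silyl cation at C6 gives up its silyl group to chloride to leave the C5 vinyl group, and enolate 15 is protonated on work-up (intramolecular Hosomi–Sakurai conjugate addition). The closest known reactions are TiCl4-promoted cyclisations of (E)-allylsilanes onto acyclic β-methyl enones, which give cyclohexanes with a quaternary carbon next to a vinyl-bearing carbon. Ring A closes in a 6-exo-trig mode through a chair. C5 is controlled by C3 and the (E)-allylsilane: the silyloxy group and C6 both take equatorial sites, so the vinyl group ends up cis to the silyloxy group with H5 axial. C10 is controlled by the (E)-enone geometry: with the acyl group syn to C20 the arm can lie equatorial with its carbonyl folded over C6, whereas an axial arm would push the C9–H bond over the fully substituted C4 and its axial methyl, so C20 takes the axial site. The step needs selectivity only at C10 relative to C3, because an error at C5 can still be corrected by enolisation of the aldehyde after step 8. It is secured by the geometrically pure (E,E) substrate from steps 1 and 5 and by the low temperature. The hindered silyl ether tolerates TiCl4 at −78 °C.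

Step 8
Reactants: 16 1-[(1S,2S,4R)-4-[(tert-butyldimethylsilyl)oxy]-2-ethenyl-1,3,3-trimethylcyclohexyl]propan-2-one
Product: 18 (1S,3R,6S)-3-[(tert-butyldimethylsilyl)oxy]-2,2,6-trimethyl-6-(2-oxopropyl)cyclohexane-1-carbaldehyde, via ozonide 17 (not isolated)
Conditions: O3, CH2Cl2, −78 °C; then PPh3, −78 °C to rt
Reagents that add atoms: ozone, [O-][O+]=O
Why: Ozonolysis of the only alkene with reductive work-up turns the vinyl group into the C6 aldehyde with loss of one carbon; the cold, neutral conditions do not epimerise C5.

Step 9
Reactants: 18 (1S,3R,6S)-3-[(tert-butyldimethylsilyl)oxy]-2,2,6-trimethyl-6-(2-oxopropyl)cyclohexane-1-carbaldehyde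
Product: 20 (4aS,6R,8aS)-6-[(tert-butyldimethylsilyl)oxy]-5,5,8a-trimethyl-4a,5,6,7,8,8a-hexahydronaphthalen-2(1H)-one, via hydroxy ketone 19 (not isolated)
Conditions: KOH, MeOH, 0 °C to rt
Reagents that add atoms: none
Why: Intramolecular aldol condensation of a 1,5-keto aldehyde: only the methyl carbon C7 can reach the aldehyde through a six-membered ring, and E1cB loss of water gives the C6=C7 enone. Ring B closes trans because both arms are equatorial on ring A, and the trans-fused enone is also expected to be the more stable isomer if C5 should enolise.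

Step 10
Reactants: 21 methyl hydrogen (R)-3-methylglutarate
Product: 22 methyl (3R)-5-hydroxy-3-methylpentanoate
Conditions: BH3·SMe2, THF, 0 °C to rt; MeOH
Reagents that add atoms: none
Why: Borane reduces a carboxylic acid much faster than an ester, so only the acid arm becomes the primary alcohol; C13 has no acidic hydrogen and keeps its configuration. The hydroxy ester is used at once to forestall lactonisation.

Step 11
Reactants: 22 methyl (3R)-5-hydroxy-3-methylpentanoate
Product: 23 methyl (3R)-3-methyl-5-oxopentanoate
Conditions: Dess–Martin periodinane, NaHCO3, CH2Cl2, 0 °C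
Reagents that add atoms: none
Why: Dess–Martin oxidation gives the aldehyde without touching the ester or the β-stereocentre.

Step 12
Reactants: 20 (4aS,6R,8aS)-6-[(tert-butyldimethylsilyl)oxy]-5,5,8a-trimethyl-4a,5,6,7,8,8a-hexahydronaphthalen-2(1H)-one; 23 methyl (3R)-3-methyl-5-oxopentanoate
Product: 25 methyl (3R)-5-[(4aS,6R,8aR)-6-[(tert-butyldimethylsilyl)oxy]-5,5,8a-trimethyl-2-oxo-1,2,4a,5,6,7,8,8a-octahydronaphthalen-1-yl]-5-hydroxy-3-methylpentanoate (mixture at C9 and C11), via lithium dienolate 24 (not isolated)
Conditions: LiN(i-Pr)2, THF, −78 °C; then 23, −78 °C; AcOH, −78 °C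
Reagents that add atoms: none
Why: Directed aldol addition: kinetic deprotonation of the enone can only take place at C9, and the cross-conjugated lithium dienolate adds to the aldehyde faster than it enolises it. The new centres at C9 and C11 need no control because both become trigonal in step 13, and the cold acidic quench prevents the aldolate from lactonising onto the ester.

Step 13
Reactants: 25 methyl (3R)-5-[(4aS,6R,8aR)-6-[(tert-butyldimethylsilyl)oxy]-5,5,8a-trimethyl-2-oxo-1,2,4a,5,6,7,8,8a-octahydronaphthalen-1-yl]-5-hydroxy-3-methylpentanoate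
Product: 27 methyl (3R)-5-[(4aS,6R,8aR)-6-[(tert-butyldimethylsilyl)oxy]-5,5,8a-trimethyl-2-oxo-4a,5,6,7,8,8a-hexahydronaphthalen-1(2H)-ylidene]-3-methylpentanoate (either alkene geometry), via mesylate 26 (not isolated)
Conditions: MsCl, Et3N, CH2Cl2, 0 °C; then DBU, rt
Reagents that add atoms: none
Why: Mesylation of the β-hydroxy ketone followed by E1cB elimination gives the C9=C11 alkylidene ketone. Activating the hydroxyl first avoids the retro-aldol that direct base treatment would invite.

Step 14
Reactants: 27 methyl (3R)-5-[(4aS,6R,8aR)-6-[(tert-butyldimethylsilyl)oxy]-5,5,8a-trimethyl-2-oxo-4a,5,6,7,8,8a-hexahydronaphthalen-1(2H)-ylidene]-3-methylpentanoate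
Product: 28 methyl (3R)-5-[(1S,4aS,6R,8aR)-6-[(tert-butyldimethylsilyl)oxy]-5,5,8a-trimethyl-2-oxodecahydronaphthalen-1-yl]-3-methylpentanoate
Conditions: H2 (1 atm), Pd/C, EtOAc, rt
Reagents that add atoms: none
Why: Heterogeneous hydrogenation saturates both enone alkenes. At C9 hydrogen is delivered to the face opposite the axial C20 methyl on the neighbouring carbon, which makes H9 axial and leaves the chain equatorial and cis to C20, as in the target.

Step 15
Reactants: 28 methyl (3R)-5-[(1S,4aS,6R,8aR)-6-[(tert-butyldimethylsilyl)oxy]-5,5,8a-trimethyl-2-oxodecahydronaphthalen-1-yl]-3-methylpentanoate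
Product: 30 methyl (3R)-5-[(1S,4aS,6R,8aR)-6-[(tert-butyldimethylsilyl)oxy]-5,5,8a-trimethyl-2-{[(trifluoromethyl)sulfonyl]oxy}-1,4,4a,5,6,7,8,8a-octahydronaphthalen-1-yl]-3-methylpentanoate, via potassium enolate 29 (not isolated)
Conditions: KN(SiMe3)2 (1.05 equiv), THF, −78 °C; then PhNTf2, −78 to 0 °C
Reagents that add atoms: N-phenylbis(trifluoromethanesulfonimide), O=S(=O)(N(c1ccccc1)S(=O)(=O)C(F)(F)F)C(F)(F)F
Why: Kinetic enolisation with a bulky amide removes a C7 methylene proton rather than the tertiary C9–H beside the quaternary carbon, and the ketone is several pK units more acidic than the ester. O-Triflation of the enolate fixes the alkene at C7=C8.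

Step 16
Reactants: 30 methyl (3R)-5-[(1S,4aS,6R,8aR)-6-[(tert-butyldimethylsilyl)oxy]-5,5,8a-trimethyl-2-{[(trifluoromethyl)sulfonyl]oxy}-1,4,4a,5,6,7,8,8a-octahydronaphthalen-1-yl]-3-methylpentanoate
Product: 31 methyl (3R)-5-[(1S,4aS,6R,8aS)-6-[(tert-butyldimethylsilyl)oxy]-2-(hydroxymethyl)-5,5,8a-trimethyl-1,4,4a,5,6,7,8,8a-octahydronaphthalen-1-yl]-3-methylpentanoate
Conditions: Bu3SnCH2OH, Pd(PPh3)4 (5 mol %), LiCl, 1,4-dioxane, 100 °C
Reagents that add atoms: (tributylstannyl)methanol, CCCC[Sn](CCCC)(CCCC)CO
Why: Stille coupling of an enol triflate with the hydroxymethyl stannane installs C17 at the alcohol oxidation level and keeps the alkene where the triflate put it. The neutral conditions spare the ester and the C9 centre.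

Step 17
Reactants: 31 methyl (3R)-5-[(1S,4aS,6R,8aS)-6-[(tert-butyldimethylsilyl)oxy]-2-(hydroxymethyl)-5,5,8a-trimethyl-1,4,4a,5,6,7,8,8a-octahydronaphthalen-1-yl]-3-methylpentanoate
Product: 32 methyl (3R)-5-[(1S,4aS,6R,8aS)-6-hydroxy-2-(hydroxymethyl)-5,5,8a-trimethyl-1,4,4a,5,6,7,8,8a-octahydronaphthalen-1-yl]-3-methylpentanoate
Conditions: HF·pyridine, THF, 0 °C to rt
Reagents that add atoms: none
Why: Fluoride cleavage of the hindered secondary silyl ether under mildly acidic, non-nucleophilic conditions frees the C3 hydroxyl without hydrolysing the ester or ionising the allylic alcohol.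

## Compound list

1 | pent-4-yn-1-ol | C#CCCCO | starting material
2 | {(1E)-5-[(dimethylalumanyl)oxy]-2-methylpent-1-en-1-yl}dimethylalumane | C[Al](C)OCCC/C(C)=C/[Al](C)C | intermediate
3 | (4E)-5-iodo-4-methylpent-4-en-1-ol | OCCC/C(C)=C/I | intermediate
4 | (4E)-5-iodo-4-methylpent-4-enal | O=CCC/C(C)=C/I | intermediate
5 | 3-methylbuta-1,2-diene | CC(C)=C=C | starting material
6 | (3-methylbut-2-en-1-yl)bis[(1R,2S,3R,5R)-2,6,6-trimethylbicyclo[3.1.1]heptan-3-yl]borane | CC(C)=CCB([C@@H]1C[C@@H]2C[C@H]([C@H]1C)C2(C)C)[C@@H]1C[C@@H]2C[C@H]([C@H]1C)C2(C)C | intermediate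
7 | (4R,7E)-8-iodo-3,3,7-trimethylocta-1,7-dien-4-yl bis[(1R,2S,3R,5R)-2,6,6-trimethylbicyclo[3.1.1]heptan-3-yl]borinate | C=CC(C)(C)[C@H](OB([C@@H]1C[C@@H]2C[C@H]([C@H]1C)C2(C)C)[C@@H]1C[C@@H]2C[C@H]([C@H]1C)C2(C)C)CC/C(C)=C/I | intermediate
8 | (4R,7E)-8-iodo-3,3,7-trimethylocta-1,7-dien-4-ol | C=CC(C)(C)[C@H](O)CC/C(C)=C/I | intermediate
9 | tert-butyl{[(4R,7E)-8-iodo-3,3,7-trimethylocta-1,7-dien-4-yl]oxy}dimethylsilane | C=CC(C)(C)[C@H](O[Si](C)(C)C(C)(C)C)CC/C(C)=C/I | intermediate
10 | allyltrimethylsilane | C=CC[Si](C)(C)C | starting material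
11 | tert-butyl{[(1E,5R,7E)-1-iodo-2,6,6-trimethyl-9-(trimethylsilyl)nona-1,7-dien-5-yl]oxy}dimethylsilane | C[Si](C)(C)C/C=C/C(C)(C)[C@H](O[Si](C)(C)C(C)(C)C)CC/C(C)=C/I | intermediate
12 | alkenyllithium from 11 (lithium in place of iodine, geometry retained) | [Li]/C=C(\C)CC[C@@H](O[Si](C)(C)C(C)(C)C)C(C)(C)/C=C/C[Si](C)(C)C | intermediate
13 | lithium alkoxide of the N-methoxy-N-methyl hemiaminal of 14 | CC(O[Li])(N(C)OC)/C=C(\C)CC[C@@H](O[Si](C)(C)C(C)(C)C)C(C)(C)/C=C/C[Si](C)(C)C | intermediate
14 | (3E,7R,9E)-7-[(tert-butyldimethylsilyl)oxy]-4,8,8-trimethyl-11-(trimethylsilyl)undeca-3,9-dien-2-one | CC(=O)/C=C(\C)CC[C@@H](O[Si](C)(C)C(C)(C)C)C(C)(C)/C=C/C[Si](C)(C)C | intermediate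
15 | trichlorotitanium enolate of 16 (C8–O–TiCl3, C8=C9) | CC(O[Ti](Cl)(Cl)Cl)=C[C@]1(C)CC[C@@H](O[Si](C)(C)C(C)(C)C)C(C)(C)[C@H]1C=C | intermediate
16 | 1-[(1S,2S,4R)-4-[(tert-butyldimethylsilyl)oxy]-2-ethenyl-1,3,3-trimethylcyclohexyl]propan-2-one | CC(=O)C[C@]1(C)CC[C@@H](O[Si](C)(C)C(C)(C)C)C(C)(C)[C@H]1C=C | intermediate
17 | 1,2,4-trioxolane (ozonide) of the vinyl group of 16 | CC(=O)C[C@]1(C)CC[C@@H](O[Si](C)(C)C(C)(C)C)C(C)(C)[C@H]1C2OCOO2 | intermediate
18 | (1S,3R,6S)-3-[(tert-butyldimethylsilyl)oxy]-2,2,6-trimethyl-6-(2-oxopropyl)cyclohexane-1-carbaldehyde | CC(=O)C[C@]1(C)CC[C@@H](O[Si](C)(C)C(C)(C)C)C(C)(C)[C@H]1C=O | intermediate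
19 | (4aS,6R,8aS)-6-[(tert-butyldimethylsilyl)oxy]-4-hydroxy-5,5,8a-trimethyloctahydronaphthalen-2(1H)-one (carbinol centre open) | O=C1CC(O)[C@@H]2C(C)(C)[C@H](O[Si](C)(C)C(C)(C)C)CC[C@@]2(C)C1 | intermediate
20 | (4aS,6R,8aS)-6-[(tert-butyldimethylsilyl)oxy]-5,5,8a-trimethyl-4a,5,6,7,8,8a-hexahydronaphthalen-2(1H)-one | O=C1C=C[C@@H]2C(C)(C)[C@H](O[Si](C)(C)C(C)(C)C)CC[C@@]2(C)C1 | intermediate
21 | methyl hydrogen (R)-3-methylglutarate | COC(=O)C[C@H](C)CC(=O)O | starting material
22 | methyl (3R)-5-hydroxy-3-methylpentanoate | COC(=O)C[C@H](C)CCO | intermediate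
23 | methyl (3R)-3-methyl-5-oxopentanoate | COC(=O)C[C@H](C)CC=O | intermediate
24 | lithium 1,3-dienolate of 20 (C8–OLi, C8=C9, C6=C7) | [Li]OC1C=C[C@@H]2C(C)(C)[C@H](O[Si](C)(C)C(C)(C)C)CC[C@@]2(C)C=1 | intermediate
25 | methyl (3R)-5-[(4aS,6R,8aR)-6-[(tert-butyldimethylsilyl)oxy]-5,5,8a-trimethyl-2-oxo-1,2,4a,5,6,7,8,8a-octahydronaphthalen-1-yl]-5-hydroxy-3-methylpentanoate (C9 and C11 open) | COC(=O)C[C@H](C)CC(O)C1C(=O)C=C[C@@H]2C(C)(C)[C@H](O[Si](C)(C)C(C)(C)C)CC[C@@]12C | intermediate
26 | C11 methanesulfonate of 25 | COC(=O)C[C@H](C)CC(OS(C)(=O)=O)C1C(=O)C=C[C@@H]2C(C)(C)[C@H](O[Si](C)(C)C(C)(C)C)CC[C@@]12C | intermediate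
27 | methyl (3R)-5-[(4aS,6R,8aR)-6-[(tert-butyldimethylsilyl)oxy]-5,5,8a-trimethyl-2-oxo-4a,5,6,7,8,8a-hexahydronaphthalen-1(2H)-ylidene]-3-methylpentanoate (alkene geometry open) | COC(=O)C[C@H](C)CC=C1C(=O)C=C[C@@H]2C(C)(C)[C@H](O[Si](C)(C)C(C)(C)C)CC[C@@]12C | intermediate
28 | methyl (3R)-5-[(1S,4aS,6R,8aR)-6-[(tert-butyldimethylsilyl)oxy]-5,5,8a-trimethyl-2-oxodecahydronaphthalen-1-yl]-3-methylpentanoate | COC(=O)C[C@H](C)CC[C@@H]1C(=O)CC[C@@H]2C(C)(C)[C@H](O[Si](C)(C)C(C)(C)C)CC[C@@]12C | intermediate
29 | potassium enolate of 28 (C8–OK, C7=C8) | COC(=O)C[C@H](C)CC[C@@H]1C(O[K])=CC[C@@H]2C(C)(C)[C@H](O[Si](C)(C)C(C)(C)C)CC[C@@]12C | intermediate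
30 | methyl (3R)-5-[(1S,4aS,6R,8aR)-6-[(tert-butyldimethylsilyl)oxy]-5,5,8a-trimethyl-2-{[(trifluoromethyl)sulfonyl]oxy}-1,4,4a,5,6,7,8,8a-octahydronaphthalen-1-yl]-3-methylpentanoate | COC(=O)C[C@H](C)CC[C@@H]1C(OS(=O)(=O)C(F)(F)F)=CC[C@@H]2C(C)(C)[C@H](O[Si](C)(C)C(C)(C)C)CC[C@@]12C | intermediate
31 | methyl (3R)-5-[(1S,4aS,6R,8aS)-6-[(tert-butyldimethylsilyl)oxy]-2-(hydroxymethyl)-5,5,8a-trimethyl-1,4,4a,5,6,7,8,8a-octahydronaphthalen-1-yl]-3-methylpentanoate | COC(=O)C[C@H](C)CC[C@@H]1C(CO)=CC[C@@H]2C(C)(C)[C@H](O[Si](C)(C)C(C)(C)C)CC[C@@]12C | intermediate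
32 | methyl (3R)-5-[(1S,4aS,6R,8aS)-6-hydroxy-2-(hydroxymethyl)-5,5,8a-trimethyl-1,4,4a,5,6,7,8,8a-octahydronaphthalen-1-yl]-3-methylpentanoate | COC(=O)C[C@H](C)CC[C@@H]1C(CO)=CC[C@@H]2C(C)(C)[C@H](O)CC[C@@]12C | target

## Step count and least certain steps

Total: 17 steps. Longest linear sequence: 15 steps (steps 1–9 and 12–17); steps 10 and 11 form the two-step side branch.

**Step 7 (key step).** The bond joins a carbon next to the quaternary C4 to a carbon that becomes quaternary. Ring closure may be slow enough for protodesilylation of the allylsilane by adventitious acid to outrun it, and the chair with the arm axial may compete, eroding facial selectivity at C10. The fallback sets out from 9 and returns at 18. Hydroboration of the terminal vinyl group with 9-BBN and oxidative work-up would give the primary alcohol F1. Iodine–lithium exchange with t-BuLi (3.1 equiv, the first equivalent making the alkoxide) and acylation with N-methoxy-N-methylacetamide would give the hydroxy enone F2, and Dess–Martin oxidation the enone aldehyde F3. Pyrrolidine and acetic acid would then form the aldehyde enamine, whose C5 adds to C10 in an intramolecular Michael reaction to give 18, which continues into step 9. This closes the same bond without silicon or Lewis acid. Because the enamine addition is reversible and C5 stays epimerisable, the outcome is no longer fixed by a single kinetic event, though C10 selectivity remains untested there as well.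

**Step 5.** The vinyl group sits on a quaternary carbon beside the silyloxy-bearing carbon, so the ruthenium carbene may fail to engage it and only self-metathesis of 10 would be seen. The fallback sets out from 9 and returns at 11. Oxidative cleavage of the terminal alkene (OsO4 cat., NaIO4, 2,6-lutidine, dioxane–water; the electron-poor iodoalkene is much less reactive) would give the aldehyde F4. Julia–Kocienski olefination with 1-phenyl-5-{[2-(trimethylsilyl)ethyl]sulfonyl}-1H-tetrazole and KN(SiMe3)2 would then give the (E)-allylsilane 11.

**Step 9.** The aldehyde carbon C5 lies between two quaternary carbons, and enolisation there before ring closure would lead to loss of the trans ring fusion. The fallback sets out from 16 and returns at 20, and never makes C5 α to a carbonyl. The kinetic enolate of the methyl ketone (LiN(i-Pr)2) is trapped with dimethyl(methylidene)ammonium iodide to give the Mannich base F5. Quaternisation with MeI and elimination with NaHCO3 give the vinyl ketone F6. Ring-closing metathesis between its enone vinyl group and the C5 vinyl group (second-generation Grubbs catalyst, toluene, 80 °C) then gives 20 directly.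

**Step 14.** Double-bond migration on palladium or incomplete facial discrimination at C9 would give a mixture of C9 epimers. The fallback sets out from 27 and returns at 28. Conjugate reduction with [(Ph3P)CuH]6 in wet THF adds hydride at C6 and C11, and the resulting C8–C9 copper enolate is protonated from the face away from C20. This replaces surface hydrogenation by kinetic protonation of a discrete enolate, where the proton source can be made bulky; it creates no new compound.

**Step 15.** Proton removal at C14 of the ester or at C9, or proton exchange between enolates, would give regioisomeric triflates and could scramble C9. The fallback sets out from 28 and returns at 31 without any enolate. Dimethylsulfonium methylide (Me3SI, n-BuLi, THF, 0 °C) converts the ketone into the spiro-epoxide F7. Diethylaluminium 2,2,6,6-tetramethylpiperidide then opens it by syn-elimination of the less hindered H7, giving the C7=C8 alkene and the C17 alcohol of 31.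

## Further compounds

F1 | step 7 | (4R,7E)-4-[(tert-butyldimethylsilyl)oxy]-8-iodo-3,3,7-trimethyloct-7-en-1-ol | OCCC(C)(C)[C@H](O[Si](C)(C)C(C)(C)C)CC/C(C)=C/I
F2 | step 7 | (3E,7R)-7-[(tert-butyldimethylsilyl)oxy]-10-hydroxy-4,8,8-trimethyldec-3-en-2-one | CC(=O)/C=C(\C)CC[C@@H](O[Si](C)(C)C(C)(C)C)C(C)(C)CCO
F3 | step 7 | (4R,7E)-4-[(tert-butyldimethylsilyl)oxy]-3,3,7-trimethyl-9-oxodec-7-enal | CC(=O)/C=C(\C)CC[C@@H](O[Si](C)(C)C(C)(C)C)C(C)(C)CC=O
F4 | step 5 | (3R,6E)-3-[(tert-butyldimethylsilyl)oxy]-7-iodo-2,2,6-trimethylhept-6-enal | O=CC(C)(C)[C@H](O[Si](C)(C)C(C)(C)C)CC/C(C)=C/I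
F5 | step 9 | 1-[(1S,2S,4R)-4-[(tert-butyldimethylsilyl)oxy]-2-ethenyl-1,3,3-trimethylcyclohexyl]-4-(dimethylamino)butan-2-one | CN(C)CCC(=O)C[C@]1(C)CC[C@@H](O[Si](C)(C)C(C)(C)C)C(C)(C)[C@H]1C=C
F6 | step 9 | 1-[(1S,2S,4R)-4-[(tert-butyldimethylsilyl)oxy]-2-ethenyl-1,3,3-trimethylcyclohexyl]but-3-en-2-one | C=CC(=O)C[C@]1(C)CC[C@@H](O[Si](C)(C)C(C)(C)C)C(C)(C)[C@H]1C=C
F0 | step 14 | none | none
F7 | step 15 | C8 spiro-epoxide of 28 (oxirane from the C8 carbonyl, C8 configuration open) | COC(=O)C[C@H](C)CC[C@@H]1C2(CO2)CC[C@@H]3C(C)(C)[C@H](O[Si](C)(C)C(C)(C)C)CC[C@@]13C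
A1 | alternative 1 | ring B allylic alcohol (C8 carbinol, C9=C10 alkene, C3 silyl ether) | O[C@@H]1CC[C@@H]2C(C)(C)[C@H](O[Si](C)(C)C(C)(C)C)CCC2=C1
A2 | alternative 1 | cyclopropyl carbinol with C20 bridging C9 and C10 | O[C@@H]1CC[C@@H]2C(C)(C)[C@H](O[Si](C)(C)C(C)(C)C)CC[C@]23C[C@H]13
A3 | alternative 2 | carvone-derived keto aldehyde (C10 methyl and 3-oxopropyl, C5 isopropenyl) | CC1=CC[C@H](C(C)=C)[C@@](C)(CCC=O)C1=O
A4 | alternative 2 | trans-fused bicyclic enone with C3 hydroxyl and C4 gem-dimethyl | CC1=CC[C@@H]2C(C)(C)[C@H](O)CC[C@@]2(C)C1=O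
A5 | alternative 3 | ring A vinylcyclohexene diene (C10=C5–C6=C7, C3 silyl ether) | C=CC1=C(C)CC[C@@H](O[Si](C)(C)C(C)(C)C)C1(C)C
A6 | alternative 3 | side-chain ynone (C8≡C9, C11 ketone, C17 silyl ether) | COC(=O)C[C@H](C)CC(=O)C#CCO[Si](C)(C)C(C)(C)C
A7 | alternative 3 | cyclohexa-1,4-diene Diels–Alder adduct | COC(=O)C[C@H](C)CC(=O)C1=C(CO[Si](C)(C)C(C)(C)C)CC=C2C(C)(C)[C@H](O[Si](C)(C)C(C)(C)C)CC[C@@]12C
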